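**Plan**

- Retrosynthesis: the five benzyl ethers come off last. Ring C of the flavanone whose ring B carries the ether oxygen (unit 1) is cut at C2–C3 and O1–C8a, then ring C of the 6-aryloxy flavanone (unit 2) at the same two bonds, then the acetyl C–C bond and the diaryl ether C–O bond.
- Forward: 2,6-dibromo-4-fluorophenol is taken to a 4-iodophenyl ether, then to the fluoro ketone and its enol silane. A one-flask Mukaiyama aldol/fluoride-triggered SNAr with 4-(benzyloxy)benzaldehyde closes ring C of unit 2. The iodide is turned into the aldehyde, the same annulation with the enol silane made from 5-fluororesorcinol closes ring C of unit 1, and hydrogenolysis follows.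
- Enabling feature: in ring A of unit 2, C8a is ortho to the C4 carbonyl and meta to the oxygens on C5 and C7. A fluorine on C8a is therefore open to attack by the C2 oxygen that the aldol places five atoms away. Ring A of unit 1 has the same pattern.
- Stereochemistry: each C2 centre is set by catalyst-controlled si-face addition of the enol silane to the aldehyde (chiral oxazaborolidinone). The ring closure makes O1–C8a and leaves the C2–O bond alone, so the configuration passes unchanged into the flavanone.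

Key step: step 7

Assumption: the oxazaborolidinone made from N-tosyl-(S)-tryptophan is taken to send enol silanes to the re face of aromatic aldehydes, so the catalyst from N-tosyl-(R)-tryptophan is specified for the si-face addition that gives the (S)-carbinols; should the sense be the reverse, the other enantiomer of the catalyst is used and nothing else changes.

**Route**

Step 1
Reactants: 1 2,6-dibromo-4-fluorophenol
Product: 2 4-fluoro-2,6-dimethoxyphenol
Conditions: NaOMe, CuBr (cat.), MeOH/DMF, 110 °C; then aq HCl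
Reagents that add atoms: sodium methoxide, C[O-].[Na+]
Why: Ullmann-type copper-catalysed methoxylation exchanges the two C–Br bonds ortho to the phenoxide (the exchange used to make syringyl phenols from 2,6-dibromophenols), while the C–F bond para to the phenoxide oxygen is not activated and should stay.

Step 2
Reactants: 2 4-fluoro-2,6-dimethoxyphenol; 3 1,4-diiodobenzene
Product: 4 5-fluoro-2-(4-iodophenoxy)-1,3-dimethoxybenzene
Conditions: CuI (10 mol%), picolinic acid (20 mol%), K3PO4, DMSO, 90 °C; 3 in threefold excess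
Reagents that add atoms: none
Why: Ullmann diaryl ether synthesis under the ligand conditions used for 2,6-disubstituted phenols should join the hindered phenol to one C–I bond, the excess of 3 holding the reaction at the mono-ether and the aryl fluoride being inert to copper.

Step 3
Reactants: 4 5-fluoro-2-(4-iodophenoxy)-1,3-dimethoxybenzene
Product: 5 5-fluoro-2-(4-iodophenoxy)benzene-1,3-diol
Conditions: BBr3, CH2Cl2, −78 → 20 °C; then H2O
Reagents that add atoms: none
Why: Lewis-acid ether cleavage with BBr3 removes both methyl groups, while the diaryl ether, the C–I bond and the C–F bond are not attacked.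

Step 4
Reactants: 5 5-fluoro-2-(4-iodophenoxy)benzene-1,3-diol
Product: 6 1-[6-fluoro-2,4-dihydroxy-3-(4-iodophenoxy)phenyl]ethan-1-one
Conditions: AcOH, BF3·OEt2 (Lewis acid), 90 °C; aq NaOAc work-up
Reagents that add atoms: acetic acid, CC(=O)O
Why: Friedel–Crafts C-acylation of the resorcinol ring (the boron trifluoride method for hydroxyacetophenones) can only go to the two equivalent free positions, each ortho to fluorine, ortho to one hydroxyl and para to the other, the iodophenyl ring being far less activated.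

Step 5
Reactants: 6 1-[6-fluoro-2,4-dihydroxy-3-(4-iodophenoxy)phenyl]ethan-1-one
Product: 7 1-[2,4-bis(benzyloxy)-6-fluoro-3-(4-iodophenoxy)phenyl]ethan-1-one
Conditions: BnBr, K2CO3, DMF, 60 °C
Reagents that add atoms: benzyl bromide, BrCc1ccccc1
Why: Williamson ether synthesis should benzylate both phenols, the hydrogen-bonded one ortho to the ketone needing the gentle heating, at a temperature too low for phenoxide attack on the C–F bond.

Step 6
Reactants: 7 1-[2,4-bis(benzyloxy)-6-fluoro-3-(4-iodophenoxy)phenyl]ethan-1-one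
Product: 8 ({1-[2,4-bis(benzyloxy)-6-fluoro-3-(4-iodophenoxy)phenyl]ethenyl}oxy)trimethylsilane
Conditions: TMSOTf, Et3N, CH2Cl2, 0 °C
Reagents that add atoms: trimethylsilyl trifluoromethanesulfonate, C[Si](C)(C)OS(=O)(=O)C(F)(F)F
Why: Soft enolisation and O-silylation of the methyl ketone, the only enolisable position, gives the silyl enol ether needed for the Mukaiyama aldol.

Step 7
Reactants: 8 ({1-[2,4-bis(benzyloxy)-6-fluoro-3-(4-iodophenoxy)phenyl]ethenyl}oxy)trimethylsilane (1.15 equiv); 9 4-(benzyloxy)benzaldehyde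
Product: 12 (2S)-5,7-bis(benzyloxy)-2-[4-(benzyloxy)phenyl]-6-(4-iodophenoxy)-2,3-dihydro-4H-chromen-4-one, via silyl aldol ether 10 (not isolated), via caesium alkoxide 11 (not isolated)
Conditions: (R)-2-butyl-4-(1H-indol-3-ylmethyl)-3-tosyl-1,3,2-oxazaborolidin-5-one (20 mol%), EtCN, −78 °C; then CsF, 18-crown-6 (cat.), DMF, −40 → 20 °C, same flask
Reagents that add atoms: none
Why: The chiral boron Lewis acid binds aldehyde 9 and enol silane 8 adds to its si face with silyl transfer (Mukaiyama aldol) to give silyl ether 10; fluoride then frees alkoxide 11, which adds to the fluorine-bearing carbon (the future C8a) and expels fluoride from the anionic σ-adduct, so that the fluoride is returned and CsF is not consumed. The closest known reaction types are the oxazaborolidinone-catalysed Mukaiyama aldol of aryl methyl ketone enol silanes with aromatic aldehydes and the fluoride-mediated SNAr etherification of silyl ethers with aryl fluorides ortho to a carbonyl group, run here in one flask. Ring C of unit 2 closes by 6-endo-trig attack of the C2 oxygen on C8a (addition–elimination), which makes O1–C8a after C2–C3. The C2 centre is set as S in the aldol stage by the catalyst alone and is not touched by the ring closure, because the bond made there is O–aryl and not O–C2. The step needs ring closure to outrun retro-aldol cleavage and β-elimination of 11: the ketone ortho to fluorine takes up the negative charge, the benzyloxy groups on the future C5 and C7 are meta to the attacked carbon and the aryloxy group para to it is twisted out of conjugation by its two ortho neighbours, and the alkoxide is formed only as fast as fluoride is released. Aldehyde 9 is the limiting partner so that no aldehyde is left for an uncatalysed, fluoride-induced aldol addition when CsF is added.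

Step 8
Reactants: 12 (2S)-5,7-bis(benzyloxy)-2-[4-(benzyloxy)phenyl]-6-(4-iodophenoxy)-2,3-dihydro-4H-chromen-4-one
Product: 13 4-({(2S)-5,7-bis(benzyloxy)-2-[4-(benzyloxy)phenyl]-4-oxo-3,4-dihydro-2H-chromen-6-yl}oxy)benzaldehyde
Conditions: Pd(PPh3)4 (5 mol%), CO (3 atm), Bu3SnH (slow addition), toluene, 50 °C
Reagents that add atoms: carbon monoxide, [C-]#[O+]
Why: Palladium-catalysed reductive carbonylation (formylation) of the aryl iodide with CO and tin hydride runs under neutral conditions, so the base-sensitive C2 centre, the ketone and the benzyl ethers should be left as they are.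

Step 9
Reactants: 14 5-fluorobenzene-1,3-diol (5-fluororesorcinol)
Product: 15 1-(2-fluoro-4,6-dihydroxyphenyl)ethan-1-one
Conditions: AcOH, BF3·OEt2 (Lewis acid), 90 °C; aq NaOAc work-up
Reagents that add atoms: acetic acid, CC(=O)O
Why: Friedel–Crafts C-acylation of a 5-substituted resorcinol should go, as with orcinol, to the position ortho to the 5-substituent and para to a hydroxyl and not to the crowded position between the two hydroxyls.

Step 10
Reactants: 15 1-(2-fluoro-4,6-dihydroxyphenyl)ethan-1-one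
Product: 16 1-[2,4-bis(benzyloxy)-6-fluorophenyl]ethan-1-one
Conditions: BnBr, K2CO3, DMF, 60 °C
Reagents that add atoms: benzyl bromide, BrCc1ccccc1
Why: Williamson ether synthesis benzylates both phenols as in step 5.

Step 11
Reactants: 16 1-[2,4-bis(benzyloxy)-6-fluorophenyl]ethan-1-one
Product: 17 ({1-[2,4-bis(benzyloxy)-6-fluorophenyl]ethenyl}oxy)trimethylsilane
Conditions: TMSOTf, Et3N, CH2Cl2, 0 °C
Reagents that add atoms: trimethylsilyl trifluoromethanesulfonate, C[Si](C)(C)OS(=O)(=O)C(F)(F)F
Why: Soft enolisation and O-silylation of the methyl ketone gives the silyl enol ether as in step 6.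

Step 12
Reactants: 13 4-({(2S)-5,7-bis(benzyloxy)-2-[4-(benzyloxy)phenyl]-4-oxo-3,4-dihydro-2H-chromen-6-yl}oxy)benzaldehyde; 17 ({1-[2,4-bis(benzyloxy)-6-fluorophenyl]ethenyl}oxy)trimethylsilane (1.3 equiv)
Product: 20 (2S)-5,7-bis(benzyloxy)-2-[4-({(2S)-5,7-bis(benzyloxy)-2-[4-(benzyloxy)phenyl]-4-oxo-3,4-dihydro-2H-chromen-6-yl}oxy)phenyl]-2,3-dihydro-4H-chromen-4-one, via silyl aldol ether 18 (not isolated), via caesium alkoxide 19 (not isolated)
Conditions: (R)-2-butyl-4-(1H-indol-3-ylmethyl)-3-tosyl-1,3,2-oxazaborolidin-5-one (30 mol%), EtCN, −78 °C; then CsF, 18-crown-6 (cat.), DMF, −40 → 20 °C, same flask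
Reagents that add atoms: none
Why: The one-flask Mukaiyama aldol/fluoride-triggered SNAr annulation of step 7 is repeated, with catalyst-controlled si-face addition of 17 to the aldehyde of 13 (a far better electrophile than its chromanone ketone) setting C2 of unit 1 as S, and 6-endo-trig attack of alkoxide 19 on the fluorinated carbon, which is ortho to the ketone and meta to both benzyloxy groups, closing ring C without touching the C2–O bond.

Step 13
Reactants: 20 (2S)-5,7-bis(benzyloxy)-2-[4-({(2S)-5,7-bis(benzyloxy)-2-[4-(benzyloxy)phenyl]-4-oxo-3,4-dihydro-2H-chromen-6-yl}oxy)phenyl]-2,3-dihydro-4H-chromen-4-one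
Product: 21 (2S)-5,7-dihydroxy-2-[4-({(2S)-5,7-dihydroxy-2-(4-hydroxyphenyl)-4-oxo-3,4-dihydro-2H-chromen-6-yl}oxy)phenyl]-2,3-dihydro-4H-chromen-4-one (CNP0184214.1)
Conditions: H2 (1 atm), 10% Pd/C, EtOAc/MeOH, 20 °C
Reagents that add atoms: none
Why: Catalytic hydrogenolysis removes the five benzyl ethers under neutral conditions, which should leave both C2 centres and both aryl ketones unchanged.

**Compound list**

1 | 2,6-dibromo-4-fluorophenol | Oc1c(Br)cc(F)cc1Br | starting material
2 | 4-fluoro-2,6-dimethoxyphenol | COc1cc(F)cc(OC)c1O | intermediate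
3 | 1,4-diiodobenzene | Ic1ccc(I)cc1 | starting material
4 | 5-fluoro-2-(4-iodophenoxy)-1,3-dimethoxybenzene | COc1cc(F)cc(OC)c1Oc1ccc(I)cc1 | intermediate
5 | 5-fluoro-2-(4-iodophenoxy)benzene-1,3-diol | Oc1cc(F)cc(O)c1Oc1ccc(I)cc1 | intermediate
6 | 1-[6-fluoro-2,4-dihydroxy-3-(4-iodophenoxy)phenyl]ethan-1-one | CC(=O)c1c(F)cc(O)c(Oc2ccc(I)cc2)c1O | intermediate
7 | 1-[2,4-bis(benzyloxy)-6-fluoro-3-(4-iodophenoxy)phenyl]ethan-1-one | CC(=O)c1c(F)cc(OCc2ccccc2)c(Oc2ccc(I)cc2)c1OCc1ccccc1 | intermediate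
8 | ({1-[2,4-bis(benzyloxy)-6-fluoro-3-(4-iodophenoxy)phenyl]ethenyl}oxy)trimethylsilane | C=C(O[Si](C)(C)C)c1c(F)cc(OCc2ccccc2)c(Oc2ccc(I)cc2)c1OCc1ccccc1 | intermediate
9 | 4-(benzyloxy)benzaldehyde | O=Cc1ccc(OCc2ccccc2)cc1 | starting material
10 | (3S)-3-[4-(benzyloxy)phenyl]-1-[2,4-bis(benzyloxy)-6-fluoro-3-(4-iodophenoxy)phenyl]-3-[(trimethylsilyl)oxy]propan-1-one | O=C(C[C@@H](c1ccc(OCc2ccccc2)cc1)O[Si](C)(C)C)c1c(F)cc(OCc2ccccc2)c(Oc2ccc(I)cc2)c1OCc1ccccc1 | intermediate
11 | caesium (1S)-1-[4-(benzyloxy)phenyl]-3-[2,4-bis(benzyloxy)-6-fluoro-3-(4-iodophenoxy)phenyl]-3-oxopropan-1-olate | O=C(C[C@@H](c1ccc(OCc2ccccc2)cc1)[O-])c1c(F)cc(OCc2ccccc2)c(Oc2ccc(I)cc2)c1OCc1ccccc1.[Cs+] | intermediate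
12 | (2S)-5,7-bis(benzyloxy)-2-[4-(benzyloxy)phenyl]-6-(4-iodophenoxy)-2,3-dihydro-4H-chromen-4-one | O=C1C[C@@H](c2ccc(OCc3ccccc3)cc2)Oc2cc(OCc3ccccc3)c(Oc3ccc(I)cc3)c(OCc3ccccc3)c21 | intermediate
13 | 4-({(2S)-5,7-bis(benzyloxy)-2-[4-(benzyloxy)phenyl]-4-oxo-3,4-dihydro-2H-chromen-6-yl}oxy)benzaldehyde | O=Cc1ccc(Oc2c(OCc3ccccc3)cc3c(c2OCc2ccccc2)C(=O)C[C@@H](c2ccc(OCc4ccccc4)cc2)O3)cc1 | intermediate
14 | 5-fluorobenzene-1,3-diol (5-fluororesorcinol) | Oc1cc(O)cc(F)c1 | starting material
15 | 1-(2-fluoro-4,6-dihydroxyphenyl)ethan-1-one | CC(=O)c1c(O)cc(O)cc1F | intermediate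
16 | 1-[2,4-bis(benzyloxy)-6-fluorophenyl]ethan-1-one | CC(=O)c1c(F)cc(OCc2ccccc2)cc1OCc1ccccc1 | intermediate
17 | ({1-[2,4-bis(benzyloxy)-6-fluorophenyl]ethenyl}oxy)trimethylsilane | C=C(O[Si](C)(C)C)c1c(F)cc(OCc2ccccc2)cc1OCc1ccccc1 | intermediate
18 | (2S)-5,7-bis(benzyloxy)-2-[4-(benzyloxy)phenyl]-6-(4-{(1S)-3-[2,4-bis(benzyloxy)-6-fluorophenyl]-3-oxo-1-[(trimethylsilyl)oxy]propyl}phenoxy)-2,3-dihydro-4H-chromen-4-one | O=C(C[C@@H](c1ccc(Oc2c(OCc3ccccc3)cc3c(c2OCc2ccccc2)C(=O)C[C@@H](c2ccc(OCc4ccccc4)cc2)O3)cc1)O[Si](C)(C)C)c1c(F)cc(OCc2ccccc2)cc1OCc1ccccc1 | intermediate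
19 | caesium (1S)-3-[2,4-bis(benzyloxy)-6-fluorophenyl]-1-[4-({(2S)-5,7-bis(benzyloxy)-2-[4-(benzyloxy)phenyl]-4-oxo-3,4-dihydro-2H-chromen-6-yl}oxy)phenyl]-3-oxopropan-1-olate | O=C(C[C@@H](c1ccc(Oc2c(OCc3ccccc3)cc3c(c2OCc2ccccc2)C(=O)C[C@@H](c2ccc(OCc4ccccc4)cc2)O3)cc1)[O-])c1c(F)cc(OCc2ccccc2)cc1OCc1ccccc1.[Cs+] | intermediate
20 | (2S)-5,7-bis(benzyloxy)-2-[4-({(2S)-5,7-bis(benzyloxy)-2-[4-(benzyloxy)phenyl]-4-oxo-3,4-dihydro-2H-chromen-6-yl}oxy)phenyl]-2,3-dihydro-4H-chromen-4-one | O=C1C[C@@H](c2ccc(Oc3c(OCc4ccccc4)cc4c(c3OCc3ccccc3)C(=O)C[C@@H](c3ccc(OCc5ccccc5)cc3)O4)cc2)Oc2cc(OCc3ccccc3)cc(OCc3ccccc3)c21 | intermediate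
21 | (2S)-5,7-dihydroxy-2-[4-({(2S)-5,7-dihydroxy-2-(4-hydroxyphenyl)-4-oxo-3,4-dihydro-2H-chromen-6-yl}oxy)phenyl]-2,3-dihydro-4H-chromen-4-one (CNP0184214.1) | O=C1C[C@@H](c2ccc(Oc3c(O)cc4c(c3O)C(=O)C[C@@H](c3ccc(O)cc3)O4)cc2)Oc2cc(O)cc(O)c21 | target

**Step count and risks**

Total step count: 13. Longest linear sequence: 10 steps (steps 1 to 8, 12 and 13); steps 9 to 11 are the side branch that joins at step 12.

Steps most likely to fail:

1. Step 7. The caesium alkoxide may cleave by retro-aldol reaction or lose its C2 oxygen by β-elimination faster than it attacks the fluorinated carbon. The closed ring may also reopen at O1–C2 under the basic fluoride and reclose without control, which would lower the enantiomeric purity. The fallback makes the O1–C2 bond instead of the O1–C8a bond and sets out from ketone 7. Exchange of fluoride for hydroxide with 2-(methylsulfonyl)ethanol and NaH in DMF should give the phenol 1-[2,4-bis(benzyloxy)-6-hydroxy-3-(4-iodophenoxy)phenyl]ethan-1-one F1. Double silylation with TMSOTf and Et3N should give the bis-silyl compound ({1-[2,4-bis(benzyloxy)-3-(4-iodophenoxy)-6-[(trimethylsilyl)oxy]phenyl]ethenyl}oxy)trimethylsilane F2. Mukaiyama aldol addition of F2 to aldehyde 9 with the (S)-tryptophan-derived enantiomer of the catalyst, followed by dilute HCl, should give the diol (3R)-3-[4-(benzyloxy)phenyl]-1-[2,4-bis(benzyloxy)-6-hydroxy-3-(4-iodophenoxy)phenyl]-3-hydroxypropan-1-one F3. Mitsunobu cyclisation (PPh3, DIAD, THF, 0 °C) with inversion at the carbinol carbon then comes back to the route at compound 12.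

2. Step 12. The same competition between ring closure, retro-aldol cleavage and β-elimination applies. In addition, the ring C already present in unit 2 may open and reclose under the basic fluoride, with loss of configuration at its C2, and the chromanone carbonyl may hold back the boron catalyst. Because a diastereomer that differs at one remote centre would be hard to remove, recrystallisation of 12 before step 8 is planned in any case. The fallback sets out from ketone 16 and aldehyde 13. Fluoride-to-hydroxide exchange on 16 (2-(methylsulfonyl)ethanol, NaH, DMF) should give 1-[2,4-bis(benzyloxy)-6-hydroxyphenyl]ethan-1-one F4. Double silylation should give ({1-[2,4-bis(benzyloxy)-6-[(trimethylsilyl)oxy]phenyl]ethenyl}oxy)trimethylsilane F5. Mukaiyama aldol addition of F5 to 13 with the (S)-tryptophan-derived catalyst and mild acid work-up should give the diol (2S)-5,7-bis(benzyloxy)-2-[4-(benzyloxy)phenyl]-6-(4-{(1R)-3-[2,4-bis(benzyloxy)-6-hydroxyphenyl]-1-hydroxy-3-oxopropyl}phenoxy)-2,3-dihydro-4H-chromen-4-one F6. Mitsunobu cyclisation with inversion comes back to the route at compound 20.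

3. Step 8. The arylpalladium intermediate may be reduced by the tin hydride before it takes up CO, which would give loss of iodine without formylation. The fallback sets out from iodide 12 and replaces carbonylation by coupling and oxidative cleavage. Stille coupling with tributyl(vinyl)stannane (Pd(PPh3)4, toluene, 100 °C, neutral) should give the styrene (2S)-5,7-bis(benzyloxy)-2-[4-(benzyloxy)phenyl]-6-(4-ethenylphenoxy)-2,3-dihydro-4H-chromen-4-one F7. Lemieux–Johnson oxidation (OsO4 cat., NaIO4, 2,6-lutidine, dioxane/H2O) then comes back to the route at compound 13.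

**Further compounds**

F1 | step 7 | 1-[2,4-bis(benzyloxy)-6-hydroxy-3-(4-iodophenoxy)phenyl]ethan-1-one | CC(=O)c1c(O)cc(OCc2ccccc2)c(Oc2ccc(I)cc2)c1OCc1ccccc1
F2 | step 7 | ({1-[2,4-bis(benzyloxy)-3-(4-iodophenoxy)-6-[(trimethylsilyl)oxy]phenyl]ethenyl}oxy)trimethylsilane | C=C(O[Si](C)(C)C)c1c(O[Si](C)(C)C)cc(OCc2ccccc2)c(Oc2ccc(I)cc2)c1OCc1ccccc1
F3 | step 7 | (3R)-3-[4-(benzyloxy)phenyl]-1-[2,4-bis(benzyloxy)-6-hydroxy-3-(4-iodophenoxy)phenyl]-3-hydroxypropan-1-one | O=C(C[C@@H](O)c1ccc(OCc2ccccc2)cc1)c1c(O)cc(OCc2ccccc2)c(Oc2ccc(I)cc2)c1OCc1ccccc1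
F4 | step 12 | 1-[2,4-bis(benzyloxy)-6-hydroxyphenyl]ethan-1-one | CC(=O)c1c(O)cc(OCc2ccccc2)cc1OCc1ccccc1
F5 | step 12 | ({1-[2,4-bis(benzyloxy)-6-[(trimethylsilyl)oxy]phenyl]ethenyl}oxy)trimethylsilane | C=C(O[Si](C)(C)C)c1c(O[Si](C)(C)C)cc(OCc2ccccc2)cc1OCc1ccccc1
F6 | step 12 | (2S)-5,7-bis(benzyloxy)-2-[4-(benzyloxy)phenyl]-6-(4-{(1R)-3-[2,4-bis(benzyloxy)-6-hydroxyphenyl]-1-hydroxy-3-oxopropyl}phenoxy)-2,3-dihydro-4H-chromen-4-one | O=C(C[C@@H](O)c1ccc(Oc2c(OCc3ccccc3)cc3c(c2OCc2ccccc2)C(=O)C[C@@H](c2ccc(OCc4ccccc4)cc2)O3)cc1)c1c(O)cc(OCc2ccccc2)cc1OCc1ccccc1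
F7 | step 8 | (2S)-5,7-bis(benzyloxy)-2-[4-(benzyloxy)phenyl]-6-(4-ethenylphenoxy)-2,3-dihydro-4H-chromen-4-one | O=C1C[C@@H](c2ccc(OCc3ccccc3)cc2)Oc2cc(OCc3ccccc3)c(Oc3ccc(C=C)cc3)c(OCc3ccccc3)c21
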